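**Retrosynthetic overview**

1. Kazinol A (15) <= methanolysis of two aryl acetates and one aryl silyl ether <= double cross-metathesis (allyl to prenyl) <= hydride for nitrogen at C4 <= cycloadduct 12.
2. 12 <= catalytic asymmetric oxa-Povarov reaction (formal inverse-demand [4+2]) of aryl oxocarbenium ion 10 (heterodiene C4a=C8a–O1=C2, from the O-aryl O-pivaloyl acetal 8) with benzyl N-vinylcarbamate 9 as the C3–C4 ethylene equivalent. Ring C is closed and C2 is set in this one step; the C4–N bond is temporary.
3. 8 <= aldehyde 4 + pivaloyl chloride + phenol 6; 4 <= double aromatic Claisen rearrangement of 3,4-bis(allyloxy)benzaldehyde, possible because both prenyl sites (C2', C5') lie ortho to the catechol oxygens of ring B.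
4. Enabling feature: C4a of ring A is ortho to O1 and para to the C7 oxygen, so the arene end of the 2-oxadiene is its most nucleophilic carbon; C3 and C4 are bare CH2 groups, and the nitrogen left at C4 sits on a doubly oxygen-activated benzylic carbon from which it can be ionized and replaced by hydride.
5. Ring order: ring B (from 3,4-dihydroxybenzaldehyde) and ring A (from resorcinol) are bought; ring C is the only ring made, last, in the key step.

Key step: step 6

Remark: flavan numbering is used (O1, C2, C3, C4, C4a, C5 to C8, C8a; ring B C1' to C6'); the given SMILES corresponds to the 2S configuration.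
Assumption: the antipode of the chiral acid that delivers the 2S series in step 6 is to be fixed in a first screen; both antipodes are equally accessible.

**Route**

Step 1
Reactants: 1 3,4-dihydroxybenzaldehyde
Product: 2 3,4-bis(allyloxy)benzaldehyde
Conditions: allyl bromide (2.5 equiv), K2CO3, DMF, 60 °C
Reagents that add atoms: allyl bromide, C=CCBr
Why: Williamson O-allylation of both phenols; no stereocentre is formed.

Step 2
Reactants: 2 3,4-bis(allyloxy)benzaldehyde
Product: 3 2,5-diallyl-3,4-dihydroxybenzaldehyde
Conditions: N,N-diethylaniline, 190 °C, argon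
Reagents that add atoms: none
Why: Two successive aromatic Claisen ([3,3]-sigmatropic) rearrangements with tautomerization; the 3-O-allyl group can only reach C2 and the 4-O-allyl group only C5, because the other ortho position of each is the oxygen-bearing carbon.

Step 3
Reactants: 3 2,5-diallyl-3,4-dihydroxybenzaldehyde
Product: 4 3,6-diallyl-4-formyl-1,2-phenylene diacetate
Conditions: Ac2O, pyridine, DMAP (cat.), CH2Cl2, 0 °C to rt
Reagents that add atoms: acetic anhydride, CC(=O)OC(C)=O
Why: DMAP-catalysed O-acetylation; the acetates make ring B electron-poor, which later keeps the benzylic O1–C2 bond from ionizing under acid.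

Step 4
Reactants: 5 resorcinol
Product: 6 3-(tert-butyldimethylsilyloxy)phenol
Conditions: TBSCl (1.0 equiv), imidazole, DMF, 0 °C; chromatography
Reagents that add atoms: tert-butyldimethylsilyl chloride, CC(C)(C)[Si](C)(C)Cl
Why: Statistical mono-silylation of a symmetric diphenol with one equivalent of silyl chloride; the mono ether should be separable from resorcinol and the bis ether.

Step 5
Reactants: 4 3,6-diallyl-4-formyl-1,2-phenylene diacetate; 6 3-(tert-butyldimethylsilyloxy)phenol
Product: 8 (3,4-diacetoxy-2,5-diallylphenyl)[3-(tert-butyldimethylsilyloxy)phenoxy]methyl pivalate (racemic at the acetal carbon), via alpha-chloro ester 7 (not isolated)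
Conditions: PivCl, ZnCl2 (5 mol %), CH2Cl2, 0 °C to rt; then 6, iPr2NEt, 0 °C; rapid filtration through Et3N-deactivated silica
Reagents that add atoms: pivaloyl chloride, CC(C)(C)C(Cl)=O
Why: ZnCl2-catalysed addition of an acyl chloride across an aldehyde C=O gives the alpha-chloroalkyl ester, which O-alkylates the phenol as acyloxyalkyl halides do (acyloxyalkyl aryl ether formation); the hindered pivaloyl group resists acyl transfer, and the racemic acetal stereocentre is erased in step 6.

Step 6
Reactants: 8 (3,4-diacetoxy-2,5-diallylphenyl)[3-(tert-butyldimethylsilyloxy)phenoxy]methyl pivalate; 9 benzyl N-vinylcarbamate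
Product: 12 benzyl N-[(2S,4S)-2-(3,4-diacetoxy-2,5-diallylphenyl)-7-(tert-butyldimethylsilyloxy)chroman-4-yl]carbamate, via aryl oxocarbenium ion 10 (not isolated), via N-acyliminium ion 11 (not isolated)
Conditions: confined chiral imidodiphosphorimidate (IDPi) Brønsted acid (BINOL-derived, 3,3'-diaryl, N-triflyl; 5 mol %), 9 (1.5 equiv, slow addition), toluene, −60 °C
Reagents that add atoms: none
Why: Proposed new method: the chiral acid protonates the pivalate carbonyl of 8 and pivalic acid leaves (the aryloxide is the poorer leaving group and the only donor left), giving aryl oxocarbenium ion 10, a cationic 2-oxadiene C4a=C8a–O1=C2, as a contact ion pair with the confined chiral anion. Enecarbamate 9, hydrogen-bonded through its N–H to that anion, adds with its CH2 terminus to one face of C2 (C2–C3 bond; 2S is set here by the catalyst) to give N-acyliminium ion 11, and C4a then attacks the iminium carbon (C4–C4a bond) in a 6-exo-trig Friedel–Crafts closure of ring C, rearomatization returning the proton to the catalyst. The closest known reaction types are the SnCl4-promoted oxa-Povarov reaction of aryl oxocarbenium ions with alkenes, the chiral phosphoric acid-catalysed Povarov reaction of N-aryl imines with this same enecarbamate and chiral-anion-controlled additions of alkenes to oxocarbenium ions; new is the enantioselective ion-pair version on an O-aryl oxocarbenium ion. Overall ring C is closed by a stepwise formal inverse-electron-demand [4+2] cycloaddition; C4 should come out cis to the C2 aryl group (4S) through a chair-like closure with both groups equatorial, but it is cleared in step 7, so only the face selection at C2 matters. The step needs closure at C4a and not at C8 (secured by C4a lying para to the C7 silyloxy group and being the unhindered ortho position), no re-ionization of the new O1–C2 bond that would racemize C2 (secured by the two electron-withdrawing acetates on ring B) and no Prins capture of 10 by the 2'-allyl group (a monosubstituted alkene is far less nucleophilic than 9, which is why allyl and not prenyl is carried at this stage).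

Step 7
Reactants: 12 benzyl N-[(2S,4S)-2-(3,4-diacetoxy-2,5-diallylphenyl)-7-(tert-butyldimethylsilyloxy)chroman-4-yl]carbamate
Product: 13 (2S)-2-(3,4-diacetoxy-2,5-diallylphenyl)-7-(tert-butyldimethylsilyloxy)chroman
Conditions: Et3SiH (3 equiv), CF3CO2H (10 equiv), CH2Cl2, −20 to 0 °C
Reagents that add atoms: none
Why: Acidolysis of the 2,4-dioxygenated benzylic carbamate (as in the cleavage of 2,4-dimethoxybenzyl carbamates) gives the C4 cation stabilized by O1 (ortho) and the C7 silyloxy group (para), which Et3SiH reduces (ionic hydrogenation); the acetate-deactivated ring B should keep O1–C2 from ionizing, so C2 is untouched, and terminal alkenes are not reduced under these conditions.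

Step 8
Reactants: 13 (2S)-2-(3,4-diacetoxy-2,5-diallylphenyl)-7-(tert-butyldimethylsilyloxy)chroman
Product: 14 (2S)-2-[3,4-diacetoxy-2,5-bis(3-methylbut-2-en-1-yl)phenyl]-7-(tert-butyldimethylsilyloxy)chroman
Conditions: second-generation Grubbs catalyst (H2IMes)(PCy3)Cl2Ru=CHPh (5 mol %), 2-methyl-2-butene/CH2Cl2, 40 °C, sealed tube
Reagents that add atoms: 2-methyl-2-butene, CC=C(C)C
Why: Olefin cross-metathesis of the two terminal allyl groups with 2-methyl-2-butene, the standard allyl-to-prenyl conversion, driven by loss of propene; the trisubstituted product alkenes should not react further and C2 is not involved.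

Step 9
Reactants: 14 (2S)-2-[3,4-diacetoxy-2,5-bis(3-methylbut-2-en-1-yl)phenyl]-7-(tert-butyldimethylsilyloxy)chroman
Product: 15 Kazinol A, (2S)-2-[3,4-dihydroxy-2,5-bis(3-methylbut-2-en-1-yl)phenyl]chroman-7-ol
Conditions: K2CO3, MeOH (degassed), argon, 0 °C to rt; aq. NH4Cl
Reagents that add atoms: none
Why: Base-mediated methanolysis (transesterification of the aryl acetates and cleavage of the aryl silyl ether, both with phenoxide leaving groups) under acid-free conditions that spare the prenyl groups ortho to the new phenols; low temperature and exclusion of oxygen protect the catechol and the C2 benzylic ether.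

**Compound list**

1 | 3,4-dihydroxybenzaldehyde | O=Cc1ccc(O)c(O)c1 | starting material
2 | 3,4-bis(allyloxy)benzaldehyde | O=Cc1ccc(OCC=C)c(OCC=C)c1 | intermediate
3 | 2,5-diallyl-3,4-dihydroxybenzaldehyde | O=Cc1cc(CC=C)c(O)c(O)c1CC=C | intermediate
4 | 3,6-diallyl-4-formyl-1,2-phenylene diacetate | O=Cc1cc(CC=C)c(OC(C)=O)c(OC(C)=O)c1CC=C | intermediate
5 | resorcinol | Oc1cccc(O)c1 | starting material
6 | 3-(tert-butyldimethylsilyloxy)phenol | CC(C)(C)[Si](C)(C)Oc1cccc(O)c1 | intermediate
7 | chloro(3,4-diacetoxy-2,5-diallylphenyl)methyl pivalate (racemic, not isolated) | CC(C)(C)C(=O)OC(Cl)c1cc(CC=C)c(OC(C)=O)c(OC(C)=O)c1CC=C | intermediate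
8 | (3,4-diacetoxy-2,5-diallylphenyl)[3-(tert-butyldimethylsilyloxy)phenoxy]methyl pivalate (racemic) | CC(C)(C)C(=O)OC(Oc1cccc(O[Si](C)(C)C(C)(C)C)c1)c1cc(CC=C)c(OC(C)=O)c(OC(C)=O)c1CC=C | intermediate
9 | benzyl N-vinylcarbamate | C=CNC(=O)OCc1ccccc1 | starting material
10 | O-[3-(tert-butyldimethylsilyloxy)phenyl] oxocarbenium ion of aldehyde 4 (ion pair with the catalyst anion, not isolated) | C=CCc1cc(C=[O+]c2cccc(O[Si](C)(C)C(C)(C)C)c2)c(CC=C)c(OC(C)=O)c1OC(C)=O | intermediate
11 | (S)-N-(benzyloxycarbonyl)iminium ion of 3-aryl-3-aryloxypropanal (not isolated) | C=CCc1cc([C@H](CC=[NH+]C(=O)OCc2ccccc2)Oc2cccc(O[Si](C)(C)C(C)(C)C)c2)c(CC=C)c(OC(C)=O)c1OC(C)=O | intermediate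
12 | benzyl N-[(2S,4S)-2-(3,4-diacetoxy-2,5-diallylphenyl)-7-(tert-butyldimethylsilyloxy)chroman-4-yl]carbamate | C=CCc1cc([C@@H]2C[C@H](NC(=O)OCc3ccccc3)c3ccc(O[Si](C)(C)C(C)(C)C)cc3O2)c(CC=C)c(OC(C)=O)c1OC(C)=O | intermediate
13 | (2S)-2-(3,4-diacetoxy-2,5-diallylphenyl)-7-(tert-butyldimethylsilyloxy)chroman | C=CCc1cc([C@@H]2CCc3ccc(O[Si](C)(C)C(C)(C)C)cc3O2)c(CC=C)c(OC(C)=O)c1OC(C)=O | intermediate
14 | (2S)-2-[3,4-diacetoxy-2,5-bis(3-methylbut-2-en-1-yl)phenyl]-7-(tert-butyldimethylsilyloxy)chroman | CC(C)=CCc1cc([C@@H]2CCc3ccc(O[Si](C)(C)C(C)(C)C)cc3O2)c(CC=C(C)C)c(OC(C)=O)c1OC(C)=O | intermediate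
15 | Kazinol A | CC(C)=CCc1cc([C@@H]2CCc3ccc(O)cc3O2)c(CC=C(C)C)c(O)c1O | target

**Step count and risks**

Total steps: 9. Longest linear sequence: 8 steps (steps 1, 2, 3, 5, 6, 7, 8, 9); step 4 is the side branch.

Steps most likely to fail:

1. Step 6 (Proposed new method). What may go wrong: poor enantiofacial discrimination within the oxocarbenium/chiral anion ion pair, a racemic background pathway, or acid-induced oligomerization of the enecarbamate overtaking ionization of 8. Fallback, known chemistry, from 8 back to 13: the chiral information is moved from the catalyst to a covalent, removable auxiliary on the dienophile. Commercial (R)-4-phenyloxazolidin-2-one is N-vinylated by vinyl transfer from butyl vinyl ether (Pd(OCOCF3)2, 4,7-diphenyl-1,10-phenanthroline) to (R)-4-phenyl-3-vinyloxazolidin-2-one F1. Acetal 8 and F1 are then combined in an achiral SnCl4-promoted oxa-Povarov reaction (CH2Cl2, −78 °C). The cis adducts form as two diastereomers that should separate on ordinary silica, so no predicted induction is relied on. The 2S diastereomer, (4R)-3-[(2S,4S)-2-(3,4-diacetoxy-2,5-diallylphenyl)-7-(tert-butyldimethylsilyloxy)chroman-4-yl]-4-phenyloxazolidin-2-one F2, is submitted to the conditions of step 7 (Et3SiH, CF3CO2H), which cleave the auxiliary from C4 and rejoin the route at 13.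

2. Step 5. What may go wrong: acyl transfer from the alpha-chloro ester to the phenol, Friedel–Crafts C-alkylation of the electron-rich phenol, capture of the acyloxy cation by the ortho allyl group, or hydrolysis of the acylal on isolation. Fallback, from 4 back to 12: the mixed acylal is replaced by a symmetric diaryl acetal. Aldehyde 4 is converted with SOCl2 and catalytic DMF (CH2Cl2, reflux) to 4-(dichloromethyl)-3,6-diallyl-1,2-phenylene diacetate F3. Double substitution with phenol 6 (2.2 equiv, iPr2NEt, Bu4NI cat., MeCN, 50 °C) should give 3,6-diallyl-4-{bis[3-(tert-butyldimethylsilyloxy)phenoxy]methyl}-1,2-phenylene diacetate F4. F4 takes the place of 8 in step 6: either aryloxy group leaves to give the same ion 10, phenol 6 is released, and the route is rejoined at 12.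

3. Step 7. What may go wrong: slow hydride capture of the C4 cation, leading to proton loss to the flav-3-ene, arylation of a second molecule, partial loss of the silyl ether, or competing opening of O1–C2. Fallback, from 12 back to 13: ionic reduction is replaced by thiol capture and radical reduction. Acid-mediated thiolysis of 12 (PhSH, BF3·OEt2, CH2Cl2, −40 °C; the classical C4 thiolysis of flavans) should give (2S)-2-(3,4-diacetoxy-2,5-diallylphenyl)-4-(phenylthio)-7-(tert-butyldimethylsilyloxy)chroman F5 as a mixture of C4 epimers. Neutral radical desulfurization (Bu3SnH, AIBN, toluene, 80 °C) then gives 13 without further exposure of C2 to acid.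

**Further compounds**

F1 | step 6 | (R)-4-phenyl-3-vinyloxazolidin-2-one | C=CN1C(=O)OC[C@H]1c1ccccc1
F2 | step 6 | (4R)-3-[(2S,4S)-2-(3,4-diacetoxy-2,5-diallylphenyl)-7-(tert-butyldimethylsilyloxy)chroman-4-yl]-4-phenyloxazolidin-2-one | C=CCc1cc([C@@H]2C[C@H](N3C(=O)OC[C@H]3c3ccccc3)c3ccc(O[Si](C)(C)C(C)(C)C)cc3O2)c(CC=C)c(OC(C)=O)c1OC(C)=O
F3 | step 5 | 4-(dichloromethyl)-3,6-diallyl-1,2-phenylene diacetate | ClC(Cl)c1cc(CC=C)c(OC(C)=O)c(OC(C)=O)c1CC=C
F4 | step 5 | 3,6-diallyl-4-{bis[3-(tert-butyldimethylsilyloxy)phenoxy]methyl}-1,2-phenylene diacetate | C=CCc1cc(C(Oc2cccc(O[Si](C)(C)C(C)(C)C)c2)Oc2cccc(O[Si](C)(C)C(C)(C)C)c2)c(CC=C)c(OC(C)=O)c1OC(C)=O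
F5 | step 7 | (2S)-2-(3,4-diacetoxy-2,5-diallylphenyl)-4-(phenylthio)-7-(tert-butyldimethylsilyloxy)chroman (C4 epimers) | C=CCc1cc([C@@H]2CC(Sc3ccccc3)c3ccc(O[Si](C)(C)C(C)(C)C)cc3O2)c(CC=C)c(OC(C)=O)c1OC(C)=O
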